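**Retrosynthetic overview**
- Target ⇐ Suzuki propenylation and ester cleavage of a 5-bromo-2-aryl-3-methyl-2,3-dihydrobenzofuran whose ring B phenol is a pivalate.
- Dihydrofuran ring (the only ring built, formed in step 10) ⇐ acid-triggered 1,2-shift of ring A from C1 to C2 of a 1,1-diarylpropan-2-ol through a spiro-cyclopropane (phenonium) that expands to the five-membered ether; this sets C3, and C2 follows as trans.
- 1,1-Diarylpropan-2-ol ⇐ invertive opening of the ring B (2R,3R)-epoxide at its benzylic carbon by the ortho-lithiated phenoxide of ring A (from catechol by methylation and dibromination).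
- Epoxide ⇐ Shi epoxidation of the (E)-propenylarene ⇐ Suzuki coupling of 4-bromosyringol pivalate ⇐ resorcinol (methylation, C2 lithiation/oxidation, para-bromination).

Assumption: the SMILES is read as the 2,3-trans (2R,3R) isomer; MeI, Br2, NBS, pivaloyl chloride and similar are treated as reagents.

**Step 1**
Reactants: 1 catechol
Product: 2 2-methoxyphenol
Conditions: MeI (1.0 equiv), K2CO3 (1.0 equiv), acetone, reflux
Reagents that add atoms: iodomethane, CI
Why: Williamson mono-O-methylation of a symmetric diphenol with one equivalent of MeI, the product being separated from catechol and veratrole by distillation.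

**Step 2**
Reactants: 2 2-methoxyphenol
Product: 4 2,4-dibromo-6-methoxyphenol, via 4-bromo-2-methoxyphenol 3 (not isolated)
Conditions: Br2 (2.05 equiv), AcOH, 15 °C
Reagents that add atoms: bromine, BrBr
Why: Electrophilic aromatic bromination directed by the free phenol OH, first para (3) and then at the only open ortho position, as in the ring bromination of 4-substituted guaiacols.

**Step 3**
Reactants: 5 resorcinol
Product: 6 1,3-dimethoxybenzene
Conditions: MeI (2.5 equiv), K2CO3, acetone, reflux
Reagents that add atoms: iodomethane, CI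
Why: Double Williamson O-methylation of both phenols.

**Step 4**
Reactants: 6 1,3-dimethoxybenzene
Product: 9 2,6-dimethoxyphenol, via 2,6-dimethoxyphenyllithium 7 (not isolated), via lithium (2,6-dimethoxyphenyl)trimethoxyborate 8 (not isolated)
Conditions: n-BuLi, THF, 0 °C → rt; B(OMe)3, −78 °C → rt; AcOH, 30 % H2O2, 0 °C → rt
Reagents that add atoms: hydrogen peroxide, OO
Why: Directed ortho-lithiation at C2 between the two methoxy groups, borylation and boronate oxidation put the phenol oxygen between them.

**Step 5**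
Reactants: 9 2,6-dimethoxyphenol
Product: 10 4-bromo-2,6-dimethoxyphenol
Conditions: NBS (1.0 equiv), CHCl3, −45 °C → rt
Reagents that add atoms: N-bromosuccinimide, O=C1CCC(=O)N1Br
Why: Electrophilic bromination para to the OH, the only position the phenol activates because both ortho positions carry OMe.

**Step 6**
Reactants: 10 4-bromo-2,6-dimethoxyphenol
Product: 11 4-bromo-2,6-dimethoxyphenyl pivalate
Conditions: PivCl, Et3N, DMAP (cat.), CH2Cl2, 0 °C → rt
Reagents that add atoms: pivaloyl chloride, CC(C)(C)C(Cl)=O
Why: O-acylation to a hindered ester that survives the epoxidation and organolithium steps and makes ring B electron-poor, which later keeps it from migrating.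

**Step 7**
Reactants: 11 4-bromo-2,6-dimethoxyphenyl pivalate; 12 (E)-prop-1-enylboronic acid
Product: 13 2,6-dimethoxy-4-[(E)-prop-1-enyl]phenyl pivalate
Conditions: Pd(dppf)Cl2 (3 mol %), K3PO4, toluene/H2O, 80 °C
Reagents that add atoms: none
Why: Suzuki–Miyaura coupling, which keeps the (E) geometry of the alkenylboronic acid.

**Step 8**
Reactants: 13 2,6-dimethoxy-4-[(E)-prop-1-enyl]phenyl pivalate
Product: 14 2,6-dimethoxy-4-[(2R,3R)-3-methyloxiran-2-yl]phenyl pivalate
Conditions: Shi ketone (D-fructose-derived, 30 mol %), Oxone (KHSO5), K2CO3, Bu4NHSO4 (cat.), MeCN/DMM–aq. Na2B4O7 buffer (pH 10.5), 0 °C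
Reagents that add atoms: potassium peroxymonosulfate (Oxone), [K+].[O-]S(=O)(=O)OO
Why: Shi asymmetric epoxidation, in which the dioxirane of the D-fructose-derived ketone gives the (R,R)-trans-epoxide through the spiro transition state, as with trans-β-methylstyrene.

**Step 9**
Reactants: 4 2,4-dibromo-6-methoxyphenol; 14 2,6-dimethoxy-4-[(2R,3R)-3-methyloxiran-2-yl]phenyl pivalate
Product: 16 4-[(1R,2R)-1-(5-bromo-2-hydroxy-3-methoxyphenyl)-2-hydroxypropyl]-2,6-dimethoxyphenyl pivalate, via lithium 4-bromo-2-lithio-6-methoxyphenolate 15 (not isolated)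
Conditions: 4, n-BuLi (2.05 equiv), THF, −78 °C; then 14, BF3·OEt2 (2.5 equiv), −78 °C; H2O
Reagents that add atoms: none
Why: Bromine–lithium exchange takes the C–Br ortho to the lithium phenoxide (chelation), and the aryllithium opens the BF3-activated epoxide by SN2 attack at the benzylic carbon with inversion (Ganem-type organolithium/BF3 epoxide opening), leaving the CH3-bearing centre R and making the diaryl centre R.

**Step 10**
Reactants: 16 4-[(1R,2R)-1-(5-bromo-2-hydroxy-3-methoxyphenyl)-2-hydroxypropyl]-2,6-dimethoxyphenyl pivalate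
Product: 17 4-[(2R,3R)-5-bromo-7-methoxy-3-methyl-2,3-dihydro-1-benzofuran-2-yl]-2,6-dimethoxyphenyl pivalate
Conditions: TfOH (20 mol %), HFIP (0.05 M), 0 → 50 °C
Reagents that add atoms: none
Why: Proposed new method: dehydrative 1,2-aryl shift with ring expansion, in which the acid ionises the secondary C–OH while ring A, which the invertive epoxide opening has placed anti to it, bridges from its hydroxyl-activated ipso carbon (phenonium ion, an O-protonated spiro[2.5]octadienone; inversion at the CH3-carbon sets C3 as R), the three-membered ring then opens heterolytically at the ring B-bearing carbon and the phenol oxygen closes the five-membered ring on the face anti to CH3 (stepwise ionic Cloke–Wilson-type expansion, trans, C2 = R); ring B is held back by its pivalate and by the cis-phenonium it would have to form, HFIP hydrogen bonding mutes direct O-attack on the C–OH carbon, and the closest known reactions are the TfOH/HFIP phenonium rearrangements of 2,2-diarylethanols and the stereospecific Cram-type solvolysis of β-aryl sulfonates.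

**Step 11**
Reactants: 17 4-[(2R,3R)-5-bromo-7-methoxy-3-methyl-2,3-dihydro-1-benzofuran-2-yl]-2,6-dimethoxyphenyl pivalate; 12 (E)-prop-1-enylboronic acid
Product: 19 target, via O-pivaloyl derivative of the target 18 (not isolated)
Conditions: Pd(dppf)Cl2 (5 mol %), K3PO4, dioxane/H2O, 85 °C; then NaOH, MeOH, 50 °C; aq. HCl to pH 5
Reagents that add atoms: none
Why: Suzuki–Miyaura coupling installs the (E)-propenyl group with retention of geometry, and saponification of the aryl pivalate in the same flask frees the phenol without touching the two stereocentres.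

**Compound list**
1 | catechol | Oc1ccccc1O | starting material
2 | 2-methoxyphenol (guaiacol) | COc1ccccc1O | intermediate
3 | 4-bromo-2-methoxyphenol | COc1cc(Br)ccc1O | intermediate
4 | 2,4-dibromo-6-methoxyphenol | COc1cc(Br)cc(Br)c1O | intermediate
5 | resorcinol | Oc1cccc(O)c1 | starting material
6 | 1,3-dimethoxybenzene | COc1cccc(OC)c1 | intermediate
7 | 2,6-dimethoxyphenyllithium | [Li]c1c(OC)cccc1OC | intermediate
8 | lithium (2,6-dimethoxyphenyl)trimethoxyborate | [Li+].CO[B-](OC)(OC)c1c(OC)cccc1OC | intermediate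
9 | 2,6-dimethoxyphenol | COc1cccc(OC)c1O | intermediate
10 | 4-bromo-2,6-dimethoxyphenol | COc1cc(Br)cc(OC)c1O | intermediate
11 | 4-bromo-2,6-dimethoxyphenyl pivalate | COc1cc(Br)cc(OC)c1OC(=O)C(C)(C)C | intermediate
12 | (E)-prop-1-enylboronic acid | C/C=C/B(O)O | starting material
13 | 2,6-dimethoxy-4-[(E)-prop-1-enyl]phenyl pivalate | C/C=C/c1cc(OC)c(OC(=O)C(C)(C)C)c(OC)c1 | intermediate
14 | 2,6-dimethoxy-4-[(2R,3R)-3-methyloxiran-2-yl]phenyl pivalate (trans-epoxide) | C[C@H]1O[C@@H]1c1cc(OC)c(OC(=O)C(C)(C)C)c(OC)c1 | intermediate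
15 | lithium 4-bromo-2-lithio-6-methoxyphenolate | [Li]Oc1c([Li])cc(Br)cc1OC | intermediate
16 | 4-[(1R,2R)-1-(5-bromo-2-hydroxy-3-methoxyphenyl)-2-hydroxypropyl]-2,6-dimethoxyphenyl pivalate | C[C@@H](O)[C@@H](c1cc(Br)cc(OC)c1O)c1cc(OC)c(OC(=O)C(C)(C)C)c(OC)c1 | intermediate
17 | 4-[(2R,3R)-5-bromo-7-methoxy-3-methyl-2,3-dihydro-1-benzofuran-2-yl]-2,6-dimethoxyphenyl pivalate (2,3-trans) | Brc1cc(OC)c2c(c1)[C@@H](C)[C@H](c1cc(OC)c(OC(=O)C(C)(C)C)c(OC)c1)O2 | intermediate
18 | 2,6-dimethoxy-4-[(2R,3R)-7-methoxy-3-methyl-5-[(E)-prop-1-enyl]-2,3-dihydro-1-benzofuran-2-yl]phenyl pivalate | C/C=C/c1cc(OC)c2c(c1)[C@@H](C)[C@H](c1cc(OC)c(OC(=O)C(C)(C)C)c(OC)c1)O2 | intermediate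
19 | 2,6-dimethoxy-4-[(2R,3R)-7-methoxy-3-methyl-5-[(E)-prop-1-enyl]-2,3-dihydro-1-benzofuran-2-yl]phenol | C/C=C/c1cc(OC)c2c(c1)[C@@H](C)[C@H](c1cc(OC)c(O)c(OC)c1)O2 | target

**Totals**
Total step count: 11. Longest linear sequence: 9 steps (steps 3–11, from resorcinol).

**Three steps most likely to fail**

Step 10 (the new step). The risks are direct attack of the phenol oxygen on the C–OH carbon (giving the 2-methyl-3-aryl isomer), migration of ring B, and a hydride shift to the diarylmethyl cation. The fallback uses known chemistry, sets out from 16 and comes back at 17. TBSCl/imidazole (DMF, 0 °C) silylates the phenol first and gives the phenolic O-TBS ether of 16 F1. MsCl/Et3N then gives the secondary mesylate of F1 F2. Buffered acetolysis (NaOAc, AcOH, 70 °C) is the classical stereospecific phenonium solvolysis; with the oxygen blocked by silicon, ring A shifts with inversion and acetate opens the bridged ion at the benzylic carbon to give 4-[(1S,2R)-1-acetoxy-2-[5-bromo-2-(tert-butyldimethylsilyloxy)-3-methoxyphenyl]propyl]-2,6-dimethoxyphenyl pivalate F3. TBAF/AcOH removes the silyl group to give the free phenol of F3 F4. BF3·OEt2 (CH2Cl2, 0 °C) ionises the benzylic acetate and the phenol closes to trans-17, the usual cyclisation of 1,2-diarylpropyl esters.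

Step 9. The risks are attack of the dianion on the ester, BF3-induced rearrangement of the epoxide, and opening at the wrong epoxide carbon. The fallback sets out from 4 (with 14) and comes back at 16. MOMCl/i-Pr2NEt gives 1,5-dibromo-3-methoxy-2-(methoxymethoxy)benzene F5. Bromine–magnesium exchange with i-PrMgCl·LiCl (THF, 0 °C → rt), directed to the bromine ortho to the OMOM group, gives [5-bromo-3-methoxy-2-(methoxymethoxy)phenyl]magnesium chloride F6. CuI (10 mol %) and 14 at −30 °C give anti-opening at the benzylic carbon by the softer aryl-copper species, leading to the phenolic O-MOM ether of 16 F7. HCl in MeOH removes the MOM group to give 16.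

Step 2. The risks are that the second bromine enters para to OMe instead of ortho to OH, and over-bromination. The fallback sets out from 2 and comes back at 15. NBS (1.0 equiv, MeCN, 0 °C) gives 3, now isolated. Iodination ortho to the hydroxyl (NIS, cat. TsOH, MeCN) gives 4-bromo-2-iodo-6-methoxyphenol F8. F8 takes the place of 4 in step 9: iodine–lithium exchange with n-BuLi (2 equiv, −78 °C) is far faster than bromine–lithium exchange, so the same dianion 15 forms without relying on ortho/para discrimination between two bromines.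

**Further compounds**
F1 | step 10 | phenolic O-TBS ether of 16, (1R,2R) | C[C@@H](O)[C@@H](c1cc(Br)cc(OC)c1O[Si](C)(C)C(C)(C)C)c1cc(OC)c(OC(=O)C(C)(C)C)c(OC)c1
F2 | step 10 | secondary mesylate of F1, (1R,2R) | C[C@@H](OS(C)(=O)=O)[C@@H](c1cc(Br)cc(OC)c1O[Si](C)(C)C(C)(C)C)c1cc(OC)c(OC(=O)C(C)(C)C)c(OC)c1
F3 | step 10 | 4-[(1S,2R)-1-acetoxy-2-[5-bromo-2-(tert-butyldimethylsilyloxy)-3-methoxyphenyl]propyl]-2,6-dimethoxyphenyl pivalate | C[C@H](c1cc(Br)cc(OC)c1O[Si](C)(C)C(C)(C)C)[C@H](OC(C)=O)c1cc(OC)c(OC(=O)C(C)(C)C)c(OC)c1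
F4 | step 10 | free phenol of F3: 4-[(1S,2R)-1-acetoxy-2-(5-bromo-2-hydroxy-3-methoxyphenyl)propyl]-2,6-dimethoxyphenyl pivalate | C[C@H](c1cc(Br)cc(OC)c1O)[C@H](OC(C)=O)c1cc(OC)c(OC(=O)C(C)(C)C)c(OC)c1
F5 | step 9 | 1,5-dibromo-3-methoxy-2-(methoxymethoxy)benzene | COCOc1c(Br)cc(Br)cc1OC
F6 | step 9 | [5-bromo-3-methoxy-2-(methoxymethoxy)phenyl]magnesium chloride | COCOc1c([Mg]Cl)cc(Br)cc1OC
F7 | step 9 | phenolic O-MOM ether of 16, (1R,2R) | C[C@@H](O)[C@@H](c1cc(Br)cc(OC)c1OCOC)c1cc(OC)c(OC(=O)C(C)(C)C)c(OC)c1
F8 | step 2 | 4-bromo-2-iodo-6-methoxyphenol | COc1cc(Br)cc(I)c1O
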